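Assumption: the target has no stereocentre, so no enantiomer question arises; 1,2,3,4-tetramethoxybenzene and methyl isovanillate are treated as catalogue chemicals.

## Retrosynthetic overview
- Rings A and B are bought intact. Only the pyran-4-one ring C is built, and it is built last.
- Key disconnection: the O1–C8a aryl C–O bond. This leads back to a 1,3-diaryl-1,3-diketone whose A ring still carries H at the future C8a, closed by dehydrogenative C–H/O–H coupling.
- C2–C3 disconnection: crossed Claisen condensation of 2,3,4,5-tetramethoxyacetophenone with methyl isovanillate.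
- C4–C4a disconnection: Friedel–Crafts acetylation of 1,2,3,4-tetramethoxybenzene.
- The 3'-OH is carried free. It is masked only in the ring-closing pot, as a labile, deactivating trifluoroacetate.

## Route

Step 1
Reactants: 1 1,2,3,4-tetramethoxybenzene
Product: 2 1-(2,3,4,5-tetramethoxyphenyl)ethan-1-one
Conditions: Ac2O (1.5 equiv), Sc(OTf)3 (10 mol %), MeNO2, 50 °C, 8 h
Reagents that add atoms: acetic anhydride CC(=O)OC(C)=O
Why: Friedel–Crafts acylation; the two free positions of 1 are equivalent and each is ortho/para to OMe, the new acyl group stops a second acylation, and a catalytic rare-earth triflate avoids the ortho-demethylation caused by stoichiometric AlCl3.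

Step 2
Reactants: 2 1-(2,3,4,5-tetramethoxyphenyl)ethan-1-one; 3 methyl 3-hydroxy-4-methoxybenzoate (methyl isovanillate, 1.3 equiv)
Product: 4 1-(3-hydroxy-4-methoxyphenyl)-3-(2,3,4,5-tetramethoxyphenyl)propane-1,3-dione (mainly the chelated enol)
Conditions: NaH (4 equiv), THF, 0 °C → reflux, 8 h (2 added slowly to 3/NaH); then 1 M HCl
Reagents that add atoms: none
Why: Crossed Claisen condensation; the methyl-ketone enolate acylates the non-enolisable ester, whose phenoxide sits meta to the ester and so is not conjugated with it, and irreversible formation of the diketonate drives the reaction.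

Step 3
Reactants: 4 1-(3-hydroxy-4-methoxyphenyl)-3-(2,3,4,5-tetramethoxyphenyl)propane-1,3-dione
Product: 7 3'-demethylnobiletin, via diketone aryl trifluoroacetate 5 (not isolated), via flavone aryl trifluoroacetate 6 (not isolated)
Conditions: (i) (CF3CO)2O (1.2 equiv), DCE–MeCN 4:1 (0.05 M), 0 °C → rt, 30 min; (ii) 3,6-di-tert-butyl-9-mesityl-10-phenylacridinium BF4 (5 mol %), Co(dmgBF2)2(MeCN)2 (5 mol %), 450 nm LED, Ar, rt, 24 h; (iii) MeOH, rt, 30 min, evaporate
Reagents that add atoms: none
Why: Proposed new method: acceptorless dehydrogenative aryl C–H/enol O–H coupling that closes the pyran-4-one; TFAA first turns the easily oxidised 3'-phenol into an electron-poor aryl trifluoroacetate 5 (B ring est. > +2.0 V vs SCE), so the excited acridinium (E* ≈ +2.1 V) oxidises the tetramethoxybenzoyl ring (est. +1.5–1.6 V) preferentially, the enol oxygen on the B-ring-side carbon attacks the only free position of that radical cation (para to 3-OMe, ortho to 5-OMe, six-membered transition state), proton loss gives a cyclohexadienyl radical, and the acid-stable cobaloxime takes this electron and the one held by the reduced acridine and releases them as H2 with the TFA made in stage (i) as proton shuttle, which rearomatises to 6 before methanol removes the labile ester to give 7; closure onto the B ring is disfavoured because its ortho C–H sites are meta to OMe and ortho/para only to the acyloxy group, and the anhydrous medium (excess TFAA scavenges water) suppresses oxidative demethylation; the closest known reaction types are acridinium/cobaloxime arene C–H amination, dehydrogenative lactonisation of 2-arylbenzoic acids, FeCl3-mediated enol-O/aryl C–H closure to benzofurans, and base- or Cu-mediated cyclisation of 1-(2-haloaryl)-1,3-diketones to flavones (same closure geometry); no stereocentre is formed.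

## Compound list
1 | 1,2,3,4-tetramethoxybenzene | COc1ccc(OC)c(OC)c1OC | starting material
2 | 1-(2,3,4,5-tetramethoxyphenyl)ethan-1-one | CC(=O)c1cc(OC)c(OC)c(OC)c1OC | intermediate
3 | methyl 3-hydroxy-4-methoxybenzoate | COC(=O)c1ccc(OC)c(O)c1 | starting material
4 | 1-(3-hydroxy-4-methoxyphenyl)-3-(2,3,4,5-tetramethoxyphenyl)propane-1,3-dione | COc1ccc(C(=O)CC(=O)c2cc(OC)c(OC)c(OC)c2OC)cc1O | intermediate
5 | 2-methoxy-5-[3-oxo-3-(2,3,4,5-tetramethoxyphenyl)propanoyl]phenyl trifluoroacetate (not isolated) | COc1ccc(C(=O)CC(=O)c2cc(OC)c(OC)c(OC)c2OC)cc1OC(=O)C(F)(F)F | intermediate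
6 | 2-methoxy-5-(5,6,7,8-tetramethoxy-4-oxo-4H-chromen-2-yl)phenyl trifluoroacetate (not isolated) | COc1ccc(-c2cc(=O)c3c(OC)c(OC)c(OC)c(OC)c3o2)cc1OC(=O)C(F)(F)F | intermediate
7 | 3'-demethylnobiletin, 2-(3-hydroxy-4-methoxyphenyl)-5,6,7,8-tetramethoxy-4H-chromen-4-one | COc1ccc(-c2cc(=O)c3c(OC)c(OC)c(OC)c(OC)c3o2)cc1O | target

## Step count and risks
Total steps: 3. Longest linear sequence: 3 (1 → 2 → 4 → 7).

**Step 3 (the new step, highest risk).**
- The chelated enol must rotate about C3–C4 before its oxygen can reach the arene.
- The tetramethoxyarene radical cation may be too stabilised to be trapped.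
- Ipso attack at the C2-OMe carbon with loss of MeOH would give a 6,7,8-trimethoxyflavone.
- The product is about as oxidisable as the substrate, so it slows late conversion.

The fallback uses known chemistry, sets out from 2 and returns at 7. NBS in MeCN (0 °C → rt) brominates the only free ring position to give 1-(2-bromo-3,4,5,6-tetramethoxyphenyl)ethan-1-one F1. NaH/THF Claisen condensation with commercial methyl 3-(benzyloxy)-4-methoxybenzoate, followed by an HCl quench, gives 1-[3-(benzyloxy)-4-methoxyphenyl]-3-(2-bromo-3,4,5,6-tetramethoxyphenyl)propane-1,3-dione F2. CuI/1,10-phenanthroline (10 mol %), K2CO3, DMF, 110 °C then closes the same O1–C8a bond by intramolecular Ullmann-type O-arylation. This gives 2-[3-(benzyloxy)-4-methoxyphenyl]-5,6,7,8-tetramethoxy-4H-chromen-4-one F3. H2 (1 atm), Pd/C, EtOAc–MeOH removes the benzyl group to give 7.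

**Step 2.**
- The phenoxide-bearing ester may be poorly soluble and sluggish.
- A slow acylation would let 2 self-condense.

The fallback replaces acylation by aldol addition and oxidation; it sets out from 2 and returns at 4. The LDA enolate of 2 (THF, −78 °C) adds to commercial 3-(benzyloxy)-4-methoxybenzaldehyde, and an AcOH quench gives rac-3-[3-(benzyloxy)-4-methoxyphenyl]-3-hydroxy-1-(2,3,4,5-tetramethoxyphenyl)propan-1-one F4. IBX in EtOAc at reflux oxidises it to 1-[3-(benzyloxy)-4-methoxyphenyl]-3-(2,3,4,5-tetramethoxyphenyl)propane-1,3-dione F5. H2, Pd/C, EtOAc then gives 4.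

**Step 1.**
- The flanked, twisted OMe groups lower the ring's reactivity.
- Forcing Lewis-acid conditions would risk loss of the ortho methyl ether.

The fallback switches from electrophilic substitution to directed metalation; it sets out from 1 and returns at 2. n-BuLi/TMEDA in THF at 0 °C ortho-lithiates 1 to (2,3,4,5-tetramethoxyphenyl)lithium F6. This is acylated with N-methoxy-N-methylacetamide (−78 °C → rt, aq. HCl quench) to give 2.

## Further compounds
F1 | step 3 | 1-(2-bromo-3,4,5,6-tetramethoxyphenyl)ethan-1-one | CC(=O)c1c(Br)c(OC)c(OC)c(OC)c1OC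
F2 | step 3 | 1-[3-(benzyloxy)-4-methoxyphenyl]-3-(2-bromo-3,4,5,6-tetramethoxyphenyl)propane-1,3-dione | COc1ccc(C(=O)CC(=O)c2c(Br)c(OC)c(OC)c(OC)c2OC)cc1OCc1ccccc1
F3 | step 3 | 2-[3-(benzyloxy)-4-methoxyphenyl]-5,6,7,8-tetramethoxy-4H-chromen-4-one | COc1ccc(-c2cc(=O)c3c(OC)c(OC)c(OC)c(OC)c3o2)cc1OCc1ccccc1
F4 | step 2 | rac-3-[3-(benzyloxy)-4-methoxyphenyl]-3-hydroxy-1-(2,3,4,5-tetramethoxyphenyl)propan-1-one | COc1ccc(C(O)CC(=O)c2cc(OC)c(OC)c(OC)c2OC)cc1OCc1ccccc1
F5 | step 2 | 1-[3-(benzyloxy)-4-methoxyphenyl]-3-(2,3,4,5-tetramethoxyphenyl)propane-1,3-dione | COc1ccc(C(=O)CC(=O)c2cc(OC)c(OC)c(OC)c2OC)cc1OCc1ccccc1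
F6 | step 1 | (2,3,4,5-tetramethoxyphenyl)lithium | [Li]c1cc(OC)c(OC)c(OC)c1OC
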